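(The numbers in the tables are simulated for an exercise, and the scatter is random.)

Read gamma and theta as one curve on two clocks, since that is the way to carry them over to the flasks asked about.

| flask | Z | E | G | temperature | remark | time |
|---|---|---|---|---|---|---|
| gamma | 40 mM | 60 mM | 12 mM | 65 °C | run made earlier |  |
| theta | 40 mM | 60 mM | 8 mM | 76 °C | run made earlier |  |
| alpha | 40 mM | 60 mM | 18 mM | 65 °C | run made earlier |  |
| epsilon | 80 mM | 60 mM | 12 mM | 76 °C | run made earlier |  |
| dusk | 40 mM | 60.0 mM (fed, over 5.0 h) | 12.0 mM | 70 °C | all else is in the flask from the start; the feed brings no volume worth counting | 8.0 h |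
| spring | 40 mM | 60.0 mM | 12.0 mM |  | everything together at the start at 40 °C, warmed to 70 °C at 5.0 h | 8.0 h |
| autumn | 40 mM (fed, over 5.0 h) | 60.0 mM | 12.0 mM | 70 °C | all else is in the flask from the start; the feed brings no volume worth counting | 8.0 h |
| midnight | 40 mM (fed, over 80 min) | 60.0 mM | 12.0 mM | 70 °C | all else is in the flask from the start; the feed brings no volume worth counting | 8.0 h |
| noon | 40 mM (fed, over 5.0 h) | 60.0 mM | 12.0 mM |  | the addition at 40 °C, then warmed to 70 °C; the feed brings no volume worth counting | 8.0 h |

- gamma (time / h: J / %): 0.667: 1.8; 1.00: 2.3; 2.00: 6.2; 3.00: 11.4; 5.00: 18.0; 8.00: 22.0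
- theta (time / h: J / %): 0.667: 5.7; 1.00: 9.7; 2.00: 19.3; 3.00: 23.9; 5.00: 26.6; 8.00: 26.5
- alpha (time / h: J / %): 0.667: 1.4; 1.00: 2.2; 2.00: 7.0; 3.00: 11.8; 5.00: 17.4; 8.00: 21.4
- epsilon (time / h: J / %): 0.667: 4.4; 2.00: 12.5; 4.00: 14.8; 6.00: 13.7; 8.00: 13.2

(standard deviation of a reading: 0.3 percentage points)



- which flask leads in amount of J, in percent of the Z charged ("all alike" within 1.5 percentage points) (dusk / spring / autumn / midnight / noon / all alike)
- how much J is there at the end, in percent of the Z charged: dusk
- how much J is there at the end, in percent of the Z charged: spring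
- how much J is there at the end, in percent of the Z charged: autumn
- how much J is there at the end, in percent of the Z charged: midnight
- how much J is there at the end, in percent of the Z charged: noon

I began from rate constants: a rate constant k grows with temperature as exp(−Ea/RT), where Ea is the activation energy, R the gas constant and T the absolute temperature, so its logarithm falls on a straight line against the reciprocal of T. If the steps in a flask have similar Ea, warming shortens the clock, and the curve of J at one temperature is the curve at another with its hours stretched by one factor. Alpha, with 18 mM of G against gamma's 12 mM, read 17.4% at 5.00 h where gamma read 18.0%, so I set aside theta's lower G. Gamma read 18.0% at 5.00 h and theta, at 76 °C, read 19.3% at 2.00 h, so I took these two as like points and read a stretch of about 2.50, or 0.398 of a power of ten, and from it Ea of about 81.8 kJ mol⁻¹. The two curves part late, though, by 1.9 percentage points between theta at 3.00 h and gamma at 8.00 h, so I trusted this clock to that width.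

I then defined the cold factor F, the number of hours at 40 °C that do the work of one hour at 70 °C, and it came to 15.6, which is 1.19 powers of ten; likewise the factor between the clock at 70 °C and the clock at gamma's 65 °C came to 1.53. Spring has gamma's charges, and its cold 5.0 h shrank to 0.321 h, so it had 3.32 h at 70 °C, or 5.07 h on gamma's clock, and I committed to about the 18.0% gamma read at 5.00 h. Counting a fed charge by its mean hours in the flask, dusk and autumn each had 8.40 h on gamma's clock, near gamma's 22.0%, and midnight had 11.2 h, past gamma's last reading, so I put midnight first.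

The forecast named autumn as leader, with 15% for dusk, 19% for spring, 27% for autumn, 25% for midnight and 21% for noon, holding that “A slow E feed starves the second step”.

Midnight led at 24.4%, ahead of dusk at 22.9% and autumn at 22.6%, and spring stood at 18.6%, with 58.4% of its Z left at 8.00 h.

    Z + E ⇌ L + Q (K = 1.70, k = 3.70 M⁻¹ h⁻¹, Ea = 80.0 kJ mol⁻¹, ΔH = −11.0 kJ mol⁻¹)
    Q + E ⇌ L + J (K = 2.00, k = 12.0 M⁻¹ h⁻¹, Ea = 86.0 kJ mol⁻¹, ΔH = 38.0 kJ mol⁻¹)
    J + E ⇌ L + X (K = 0.520, k = 1.90 M⁻¹ h⁻¹, Ea = 90.0 kJ mol⁻¹, ΔH = 18.0 kJ mol⁻¹)
    Q + G → D (k = 4.10 M⁻¹ h⁻¹, Ea = 81.0 kJ mol⁻¹)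
    (constants at 70 °C)

Noon took the cold factor once more: its Z came in evenly during the cold hours, so on average it stood through half of them, which gave 3.16 h at 70 °C, or 4.83 h on gamma's clock, less than spring's 5.07 h, and noon ended at 18.0%.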